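The rate constants were chosen freely; the result is computed.

Start from what remains.

    substrate + free catalyst ⇌ free catalyst + open intermediate (K1 = 2.7, k1 = 7.2 M⁻¹ s⁻¹)
    free catalyst + open intermediate ⇌ catalyst intermediate (K2 = 2.3 M⁻¹, k2 = 17 M⁻¹ s⁻¹)
    reagent + catalyst intermediate → free catalyst + target (k3 = 5.2 M⁻¹ s⁻¹)
    target ⇌ isomer of the product (K4 = 1.2, k4 = 0.013 s⁻¹)

substrate 0.31 M; reagent 0.372 M; free catalyst 0.53 mM; time 2.5 min

- at 2.5 min, what has stopped the reaction, if anything has (no working catalyst is left / the reagent has run out first / it is still moving / forward and back rates have come level / all of the substrate has reacted)
- part of the substrate gone at 2.5 min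
- the target standing at 2.5 min, as a percentage of the substrate charged
- the open intermediate standing at 2.5 min, as a percentage of the substrate charged

- the reaction counts as stopped when no species that holds the substrate changes by six tenths of a point or more over the second half of the time
- run time (flask): 2.5 min

Follow the fraction of substrate left, not the fraction made. At fixed catalyst the first step is a reversible pseudo-first-order change. By itself it would end with 27.0% of the substrate standing, and the distance to that balance shrinks as exp(−N). Add its forward and back constants: 9.87 M⁻¹ s⁻¹. Multiply by the charged catalyst and the time: N = 0.784, the turnover dose. Drop the leak on to target for now. On this first estimate 60.3% of the substrate is left.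

The weak link is the catalyst, which is not free throughout. Catalyst intermediate has a half-life of 0.36 s by the step to target, far shorter than the 2.5 min run, so hold it steady: c(catalyst intermediate)/c(free catalyst) = 1.82 M⁻¹ times c(open intermediate). Let the gone substrate stand as open intermediate, about 0.123 M. This estimate puts free catalyst at 81.7% at the end and, taking the mean with the start, at 90.8% on average. The reforged dose leaves 62.8%, a conversion of 37.2%. On this estimate half of the distance to the balance of the first step remains, so call the flask still moving. My reckoning stops there, without a split of the gone substrate.

The forecast says it is still moving, with conversion 37.3%, target 3.1% and open intermediate 32.5%. Its reckoning opens: “Treat the bound catalyst as steady-state”.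

| Asked | Flask |
|---|---|
| State | it is still moving |
| Conversion | 37.3% |
| Target | 3.09% |
| Open intermediate | 32.5% |

In this flask the reforged dose, 0.712, gave 62.8% on paper, and 63% of the substrate stands. Now take the neighbouring flask charged with 0.0021 M of free catalyst. Its dose is 3.11. The same reckoning gives a mean free share of 85.9% and 32.1% of the substrate left. That neighbouring flask holds 27.8%.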